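**One-step world.** In a one-step world, E + D → Q, the ratio of the two charges would show how far Q can go. The suspects form a longer chain, with Z the catalyst form that carries L, but both Q and D appear in a single listed step, D + Z -> X + Q. Dividing the rate of Q's formation by the rate of D's loss therefore gives one at each moment, and time drops out: Q made equals D spent. In this flask the D charged stands at 105% of the E charged. We call this ratio the cover C, a ceiling on Q.

- Saturday's: E 0.29 M; D 1.05 equiv; G 0.05 mol%; X 15 mol%; run made earlier
- flask: E 0.29 M; D 1.05 equiv; G 0.1 mol%; X 15 mol%; time 10 min

- Saturday's (time / s: Q / %, J / %): 10.0: 0.2, 7.0; 12.0: 0, 9.9; 20.0: 0.8, 14.8; 30.0: 0.7, 19.2; 50.0: 0, 26.2; 60.0: 1.5, 28.3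

(each reading ± 0.5 percentage points)

- as a solid, counted per litre of solution: E
- on the list of suspects stand: D + Z -> X + Q; X + L <-> Z; E <-> J; J + G -> G + L
- at the start none of E is in solution
- J means what is dissolved; the solid is not counted in it
- no earlier run changes the charge of G; that part of a forecast is a guess

* the Q standing at 10 min, as a percentage of the E charged
* concentration of J in solution at 5.0 min, in percent of saturation
* the change that raises the amount of Q at 10 min, in percent of the E charged most ("none" if none brings more than 2 percentage points) (north-west / east / north-east / north / none)
* amount of Q at 10 min, in percent of the E charged, after north-east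

- north-west: doubling the solubility of E, all else as stated
- east: doubling the amount of D, all else as stated
- north-east: doubling the dissolution coefficient of E, all else as stated
- north: doubling the amount of G, all else as stated

**Turned round.** For D to stop Q in this flask, Q would have to climb to C. But C lies 5 percentage points above the whole of E, so E is the limiting reagent. Saturday's last Q reading is 1.5% at 60.0 s, and it carries a scatter of 0.5 points. Scaled by the ratio of G, which is a guess, and carried in a straight line to 10 min, it gives us a rough 30.0%. C is 3.50 times that, so by our reckoning D does not stop Q in this flask by 10 min.

**The forecast.** It gives Q 39% (24% to 53%) at 10 min, above our figure; J at 92% of saturation at 5.0 min; north as the best change; and 42% after north-east. On D it says: “Doubling D does nothing if the Z step is fast, though that step is unproven”.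

**The flask.** At 10 min this flask holds Q at 85.5%, 46 points above the forecast and still below C, with 19% of the D charged left. At 5.0 min J stands at 78.5% of saturation. North is the best change, adding 12 points to Q at 10 min, and north-east gives 89.0%.

    D + Z → X + Q (k = 28.7 /M/s)
    X + L ⇌ Z (K = 0.791 /M, k = 0.384 /M/s)
    E ⇌ J, rate k3*(cs3 - [J]) while solid is left; crystals form when [J] > cs3 (solubility = 0.120 M, k = 0.0223 /s)
    J + G → G + L (k = 21.0 /M/s)

By the J + G step alone, with the other concentrations as charged, J has a half-life of 1.9 min, short against 10 min. By the forward X + L step alone, L has a half-life of 0.69 min at 10.0 min, shorter still.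

**Less D.** The neighbour with 0.420 equiv of D has a cover of 42.0%, below the whole of its E, so its ceiling on Q is 42.0%. Computed, that neighbour reaches Q 42.0% at 10 min, with 0% of its D left and L at 48.2%.

(All runs are calculated for an exercise, noise included.)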